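**Plan**
1. Retrosynthesis: the C20 methyl and ring C are cut together at C9–C11 and C11–C20 (a cyclopropane from a C12 diazomethyl ketone and a C9 exocyclic methylene). Ring A is cut at C7–C8 (carbonyl-ene), ring B at C3–C4 and C5–C10 (Diels–Alder), the lactone at O–C18.
2. Enabling feature: C9, the quaternary carbon common to rings A and C, carries the C20 methyl and the ring C methylene C11 next to the C12 furyl ketone. A cyclopropane C9–C11–C20 releases exactly this pair when C11–C20 is cleaved.
3. Forward order: furan ester to a 2-silyloxy diene; Diels–Alder with a formyl acrylate closes ring B; lactone; carbonyl-ene closure of ring A; copper carbenoid cyclopropanation closes ring C; iodide opening and tin hydride give the methyl.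
4. Stereochemistry: C5 and C10 come from the catalyst-controlled endo Diels–Alder. C1 is set by equilibration, C2 by axial hydride attack, C7 and C8 by the chair ene transition state of the (E)-butenyl group, C9 by the face selectivity of the tethered carbenoid.

Key step: step 18

Numbering and faces: C1 (CH bearing the furan), C2 (carbinol), C3=C4, C5 (quaternary, bears C19H2–O), C6, C7 (acetoxy), C8 (bears C17H3), C9 (bears C20H3 and C11H2), C10 (ring-fusion CH), C12 (ketone), C13–C16 (furan; C16 on C1, C13 on C12), C18 (lactone carbonyl on C4). Ring A = C5–C10, ring B = C1–C5 with C10, ring C = the seven-membered ring. β is the face of C19. TBS = tert-butyldimethylsilyl.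

Assumption: the sense of induction in step 6 is taken from the formyl C–H···O binding model for 2-substituted enals on the oxazaborolidinium ion, which assigns the (R)-catalyst to the required C5 configuration; this is a model assignment and has to be confirmed on the first adduct.

**Route**

Step 1
Reactants: 1 2-methylfuran-3-carboxylic acid
Product: 2 allyl 2-methylfuran-3-carboxylate
Conditions: allyl bromide, K2CO3, DMF, rt
Reagents that add atoms: allyl bromide, C=CCBr
Why: Carboxylate O-alkylation (SN2) installs an ester that zerovalent palladium can later remove without touching the lactone and the acetate; no stereocentre is formed.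

Step 2
Reactants: 2 allyl 2-methylfuran-3-carboxylate; 3 N-methoxy-N-methylacetamide
Product: 5 allyl 2-(2-oxopropyl)furan-3-carboxylate, via lithiated ester 4 (not isolated)
Conditions: LiN(i-Pr)2, THF, –78 °C; then 3; aq. NH4Cl
Reagents that add atoms: none
Why: LiN(i-Pr)2 deprotonates the 2-methyl group (vinylogous ester enolate) and the carbanion is acylated by the Weinreb amide, whose chelated tetrahedral adduct prevents a second addition (Weinreb ketone synthesis).

Step 3
Reactants: 5 allyl 2-(2-oxopropyl)furan-3-carboxylate; 6 (E)-2-methylbut-2-enal (tiglic aldehyde)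
Product: 7 allyl 2-[(3E,5E)-5-methyl-2-oxohepta-3,5-dien-3-yl]furan-3-carboxylate
Conditions: piperidine (cat.), AcOH (cat.), toluene, reflux, Dean–Stark
Reagents that add atoms: none
Why: Knoevenagel condensation at the methylene activated by the ketone and the furan ester; reversible amine addition lets the new C1=C10 bond settle in the (E)-form with the dienyl group trans to acetyl, and the (E)-geometry of tiglic aldehyde is carried over unchanged.

Step 4
Reactants: 7 allyl 2-[(3E,5E)-5-methyl-2-oxohepta-3,5-dien-3-yl]furan-3-carboxylate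
Product: 8 allyl 2-[(3E,5E)-2-(TBS-oxy)-5-methylhepta-1,3,5-trien-3-yl]furan-3-carboxylate
Conditions: TBSOTf, Et3N, CH2Cl2, 0 °C
Reagents that add atoms: tert-butyldimethylsilyl trifluoromethanesulfonate, CC(C)(C)[Si](C)(C)OS(=O)(=O)C(F)(F)F
Why: Soft enolisation (silyl triflate and amine) of the only enolisable position, the acetyl methyl, gives the 2-silyloxy diene whose unsubstituted terminus (future C3) is the nucleophilic one.

Step 5
Reactants: 9 4-(TBS-oxy)butanal; 10 ethyl glyoxylate
Product: 11 ethyl (E)-5-(TBS-oxy)-3-formylpent-2-enoate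
Conditions: pyrrolidine (cat.), AcOH (cat.), toluene, 4 Å MS, 40 °C
Reagents that add atoms: none
Why: Amine-catalysed aldol condensation: the enamine of 9 adds to the glyoxylate aldehyde and water is lost to the conjugated enal, the (E)-isomer (formyl trans to CO2Et) being the thermodynamic one.

Step 6
Reactants: 8 silyloxy triene; 11 formyl acrylate
Product: 12 ring B cycloadduct: ethyl 4-[3-(allyloxycarbonyl)furan-2-yl]-5-[(E)-but-2-en-2-yl]-6-formyl-3-(TBS-oxy)-6-[2-(TBS-oxy)ethyl]cyclohex-3-ene-1-carboxylate (formyl β and cis to the butenyl group; CO2Et trans to formyl)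
Conditions: (R)-3,3-diphenyl-1-(o-tolyl)tetrahydro-1H,3H-pyrrolo[1,2-c][1,3,2]oxazaborole (20 mol %), Tf2NH (20 mol %), CH2Cl2, –78 to –40 °C
Reagents that add atoms: none
Why: Oxazaborolidinium-catalysed enantioselective Diels–Alder reaction: the Lewis acid-bound formyl group makes C4 the electrophilic terminus, so the unsubstituted diene terminus C3 bonds to C4 and C10 bonds to C5 (silyloxy group para and C10 substituent ortho to the formyl-bearing carbon); the endo formyl group ends cis to the butenyl group (C19 β, 10-H α), and the catalyst selects the enal face and with it the absolute configuration of C5 and C10.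

Step 7
Reactants: 12 ring B cycloadduct
Product: 14 enol ether lactone (cis-fused C19–O–C18 γ-lactone on C5/C4; C1=C2 silyl enol ether retained), via hydroxy ester 13 (not isolated)
Conditions: NaBH4, EtOH, –20 °C; aq. work-up; then KOt-Bu (0.2 equiv), THF, 0 °C
Reagents that add atoms: none
Why: NaBH4 reduces only the aldehyde, and catalytic alkoxide epimerises the ester-bearing C4 so that the C19 alkoxide closes the cis-fused γ-lactone by transesterification; the C4 configuration is of no consequence because C4 becomes sp2 in step 11.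

Step 8
Reactants: 14 enol ether lactone
Product: 15 keto lactone (C2 ketone; furan on C1 α and trans to the butenyl group on C10)
Conditions: Bu4NF (1.1 equiv), AcOH (1.1 equiv), THF, –40 to 0 °C; then DBU (0.2 equiv), CH2Cl2, rt
Reagents that add atoms: none
Why: Fluoride cleaves the silyl enol ether far faster than the primary alkyl silyl ether (an enolate is the better leaving group), and base equilibration of the α-furyl ketone places the furan equatorial (1α), the axial epimer suffering a 1,3-diaxial contact with C19.

Step 9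
Reactants: 15 keto lactone
Product: 16 2β-alcohol
Conditions: NaBH4, MeOH, –40 °C
Reagents that add atoms: none
Why: Ketone reduction in which NaBH4 attacks the cyclohexanone axially from the unhindered α face (only axial hydrogens at C4 and C10) and gives the equatorial 2β-alcohol, trans to the furan.

Step 10
Reactants: 16 2β-alcohol
Product: 17 bis-silyl ether lactone (2β-OTBS)
Conditions: TBSOTf, 2,6-lutidine, CH2Cl2, –78 to 0 °C
Reagents that add atoms: tert-butyldimethylsilyl trifluoromethanesulfonate, CC(C)(C)[Si](C)(C)OS(=O)(=O)C(F)(F)F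
Why: Silylation of the hindered secondary alcohol with the silyl triflate and a weak base that does not enolise the lactone.

Step 11
Reactants: 17 bis-silyl ether lactone
Product: 21 unsaturated lactone (C3=C4 conjugated with C18), via lithium enolate 18 (not isolated), via selenide 19 (not isolated), via selenoxide 20 (not isolated)
Conditions: LiN(i-Pr)2, THF, –78 °C; PhSeBr; then 30% H2O2, pyridine, CH2Cl2, 0 °C to rt
Reagents that add atoms: none
Why: α-Selenenylation of the lactone enolate followed by oxidation and syn elimination of the selenoxide; C5 is quaternary, so the elimination can only run towards C3.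

Step 12
Reactants: 21 unsaturated lactone
Product: 22 primary alcohol (C7–OH; 2β-OTBS kept)
Conditions: HF·pyridine, pyridine, THF, 0 °C
Reagents that add atoms: none
Why: Buffered fluoride desilylation removes the unhindered primary silyl ether much faster than the secondary one flanked by C1 and the alkene.

Step 13
Reactants: 22 primary alcohol
Product: 23 aldehyde (C7 formyl on the C6 methylene of C5)
Conditions: Dess–Martin periodinane, NaHCO3, CH2Cl2, rt
Reagents that add atoms: none
Why: Dess–Martin oxidation of the primary alcohol under buffered conditions; the aldehyde has no α-stereocentre to lose.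

Step 14
Reactants: 23 aldehyde
Product: 24 ring A alcohol (trans-decalin; 7β-OH axial, 8β-CH3 equatorial, C9=C20H2 exocyclic)
Conditions: Me2AlCl (2.5 equiv), CH2Cl2, –78 to –20 °C
Reagents that add atoms: none
Why: Lewis acid-promoted intramolecular carbonyl-ene reaction of type 2 (tether on the central carbon of the ene unit): C7 bonds to C8 while a hydrogen of the C9 methyl passes to oxygen and leaves the exocyclic methylene; in the chair transition state of the forming trans-decalin the aluminium-bound oxygen must be axial to reach that methyl, which gives the 7β-alcohol, and the (E)-alkene geometry places the C8 methyl equatorial (β).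

Step 15
Reactants: 24 ring A alcohol
Product: 25 7β-acetate
Conditions: Ac2O, DMAP, Et3N, CH2Cl2, rt
Reagents that add atoms: acetic anhydride, CC(=O)OC(C)=O
Why: DMAP-catalysed acylation of the axial secondary alcohol.

Step 16
Reactants: 25 7β-acetate
Product: 26 furan-3-carboxylic acid
Conditions: Pd(PPh3)4 (5 mol %), N-methylaniline, THF, rt
Reagents that add atoms: none
Why: Tsuji–Trost deallylation: zerovalent palladium ionises the allyl ester and the amine traps the π-allyl fragment under neutral conditions that leave lactone, acetate and silyl ether intact.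

Step 17
Reactants: 26 furan-3-carboxylic acid
Product: 28 diazomethyl ketone, via acid chloride 27 (not isolated)
Conditions: 1-chloro-N,N,2-trimethylprop-1-en-1-amine, CH2Cl2, 0 °C to rt; then CH2N2 (3 equiv), Et2O, –10 °C, short contact
Reagents that add atoms: diazomethane, C=[N+]=[N-]
Why: Neutral chlorination of the acid with the α-chloro enamine followed by acylation of diazomethane (first stage of the Arndt–Eistert sequence), a second equivalent of diazomethane taking up the HCl; low temperature and short contact keep the alkylidene lactone from acting as a dipolarophile.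

Step 18
Reactants: 28 diazomethyl ketone
Product: 29 cyclopropyl ketone (spiro-fused cyclopropane C9–C11–C20 closing ring C)
Conditions: Cu(acac)2 (10 mol %), toluene, 100 °C, slow addition at high dilution
Reagents that add atoms: none
Why: The divalent copper acetylacetonate decomposes the diazo ketone with loss of N2 to an electrophilic copper keto carbenoid, which adds to the 1,1-disubstituted C9=C20 alkene in a concerted, asynchronous [2+1] step; the closest known reaction type is the copper-catalysed intramolecular cyclopropanation of unsaturated α-diazo ketones. Ring C closes in the 7-exo sense as the carbenoid carbon C11 bonds to C9, and the three-membered ring closes as C11 bonds to C20. C9 is set by the alkene face that is attacked: the tether starts at the equatorial furan on C1, so C11 can reach C9 only from the equatorial α side, and the β face is also screened by axial C19 and the axial 7-acetoxy group, which leaves C20 axial. C11 follows from the suprafacial addition, because a cyclopropane fused to the seven-membered ring must be cis. The step needs cyclopropanation to win over insertion into the C1–H bond and over carbene dimerisation; a copper carbenoid prefers π bonds to C–H bonds, the electron-rich methylene is held next to it by the rigid decalin, and slow addition keeps the diazo concentration low.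

Step 19
Reactants: 29 cyclopropyl ketone
Product: 31 iodo ketone (C20H2I on C9; C11H2 restored), via silyl enol ether 30 (not isolated)
Conditions: TMSCl, NaI, MeCN, –20 to 0 °C; aq. NaHCO3/Na2S2O3
Reagents that add atoms: sodium iodide, [Na+].[I-]
Why: Homo-conjugate opening of the cyclopropyl ketone by iodotrimethylsilane made in the flask: silylation of the ketone activates the ring, the C11–C20 bond lies parallel to the carbonyl π system, and iodide attacks primary C20, the only accessible carbon, in SN2 fashion, so C9 keeps its configuration and the enol ether is hydrolysed on work-up.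

Step 20
Reactants: 31 iodo ketone
Product: 32 silyl ether of the target (C20 methyl in place)
Conditions: Bu3SnH, AIBN (cat.), benzene, 80 °C
Reagents that add atoms: none
Why: Radical chain dehalogenation of the primary neopentyl iodide turns CH2I into the C20 methyl without touching C9.

Step 21
Reactants: 32 silyl ether of the target
Product: 33 CNP0182929.1
Conditions: HF·pyridine, MeCN, 0 °C to rt
Reagents that add atoms: none
Why: Fluoride-mediated cleavage of the secondary silyl ether under mildly acidic conditions that spare the acetate and the lactone.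

**Compound list**
1 | 2-methylfuran-3-carboxylic acid | Cc1occc1C(O)=O | starting material
2 | allyl 2-methylfuran-3-carboxylate | Cc1occc1C(=O)OCC=C | intermediate
3 | N-methoxy-N-methylacetamide | CC(=O)N(C)OC | starting material
4 | lithiated ester, allyl 2-(lithiomethyl)furan-3-carboxylate | [Li]Cc1occc1C(=O)OCC=C | intermediate
5 | allyl 2-(2-oxopropyl)furan-3-carboxylate | CC(=O)Cc1occc1C(=O)OCC=C | intermediate
6 | (E)-2-methylbut-2-enal (tiglic aldehyde) | C/C=C(C)/C=O | starting material
7 | allyl 2-[(3E,5E)-5-methyl-2-oxohepta-3,5-dien-3-yl]furan-3-carboxylate | CC(=O)/C(c1occc1C(=O)OCC=C)=C/C(C)=C/C | intermediate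
8 | allyl 2-[(3E,5E)-2-(TBS-oxy)-5-methylhepta-1,3,5-trien-3-yl]furan-3-carboxylate | C=C(O[Si](C)(C)C(C)(C)C)/C(c1occc1C(=O)OCC=C)=C/C(C)=C/C | intermediate
9 | 4-(TBS-oxy)butanal | O=CCCCO[Si](C)(C)C(C)(C)C | starting material
10 | ethyl glyoxylate | CCOC(=O)C=O | starting material
11 | ethyl (E)-5-(TBS-oxy)-3-formylpent-2-enoate | CCOC(=O)/C=C(/C=O)CCO[Si](C)(C)C(C)(C)C | intermediate
12 | ring B cycloadduct (C5 formyl β, cis to butenyl on C10; C4 ester trans to formyl; C1=C2 silyl enol ether) | CC(C)(C)[Si](C)(C)OCC[C@@]1(C=O)[C@@H](C(=O)OCC)CC(O[Si](C)(C)C(C)(C)C)=C(c2occc2C(=O)OCC=C)[C@@H]1/C(C)=C/C | intermediate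
13 | hydroxy ester (12 with C19H2OH in place of formyl) | CC(C)(C)[Si](C)(C)OCC[C@@]1(CO)[C@@H](C(=O)OCC)CC(O[Si](C)(C)C(C)(C)C)=C(c2occc2C(=O)OCC=C)[C@@H]1/C(C)=C/C | intermediate
14 | enol ether lactone (cis-fused C19–O–C18 lactone, 4-H α) | CC(C)(C)[Si](C)(C)OCC[C@@]12COC(=O)[C@@H]1CC(O[Si](C)(C)C(C)(C)C)=C(c3occc3C(=O)OCC=C)[C@@H]2/C(C)=C/C | intermediate
15 | keto lactone (C2 ketone, furan 1α) | CC(C)(C)[Si](C)(C)OCC[C@@]12COC(=O)[C@@H]1CC(=O)[C@@H](c3occc3C(=O)OCC=C)[C@@H]2/C(C)=C/C | intermediate
16 | 2β-alcohol | CC(C)(C)[Si](C)(C)OCC[C@@]12COC(=O)[C@@H]1C[C@H](O)[C@@H](c3occc3C(=O)OCC=C)[C@@H]2/C(C)=C/C | intermediate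
17 | bis-silyl ether lactone (2β-OTBS) | CC(C)(C)[Si](C)(C)OCC[C@@]12COC(=O)[C@@H]1C[C@H](O[Si](C)(C)C(C)(C)C)[C@@H](c3occc3C(=O)OCC=C)[C@@H]2/C(C)=C/C | intermediate
18 | lithium enolate of 17 | CC(C)(C)[Si](C)(C)OCC[C@@]12COC(O[Li])=C1C[C@H](O[Si](C)(C)C(C)(C)C)[C@@H](c3occc3C(=O)OCC=C)[C@@H]2/C(C)=C/C | intermediate
19 | selenide (4-phenylselanyl lactone, cis-fused) | CC(C)(C)[Si](C)(C)OCC[C@@]12COC(=O)[C@]1([Se]c3ccccc3)C[C@H](O[Si](C)(C)C(C)(C)C)[C@@H](c4occc4C(=O)OCC=C)[C@@H]2/C(C)=C/C | intermediate
20 | selenoxide of 19 | CC(C)(C)[Si](C)(C)OCC[C@@]12COC(=O)[C@]1([Se](=O)c3ccccc3)C[C@H](O[Si](C)(C)C(C)(C)C)[C@@H](c4occc4C(=O)OCC=C)[C@@H]2/C(C)=C/C | intermediate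
21 | unsaturated lactone (C3=C4, bis-silyl ether) | CC(C)(C)[Si](C)(C)OCC[C@@]12COC(=O)C1=C[C@H](O[Si](C)(C)C(C)(C)C)[C@@H](c3occc3C(=O)OCC=C)[C@@H]2/C(C)=C/C | intermediate
22 | primary alcohol (C7–OH) | OCC[C@@]12COC(=O)C1=C[C@H](O[Si](C)(C)C(C)(C)C)[C@@H](c3occc3C(=O)OCC=C)[C@@H]2/C(C)=C/C | intermediate
23 | aldehyde (C7 formyl) | O=CC[C@@]12COC(=O)C1=C[C@H](O[Si](C)(C)C(C)(C)C)[C@@H](c3occc3C(=O)OCC=C)[C@@H]2/C(C)=C/C | intermediate
24 | ring A alcohol (7β-OH, 8β-CH3, C9 exocyclic methylene, trans-decalin) | O[C@@H]1C[C@@]23COC(=O)C2=C[C@H](O[Si](C)(C)C(C)(C)C)[C@@H](c4occc4C(=O)OCC=C)[C@@H]3C(=C)[C@@H]1C | intermediate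
25 | 7β-acetate | CC(=O)O[C@@H]1C[C@@]23COC(=O)C2=C[C@H](O[Si](C)(C)C(C)(C)C)[C@@H](c4occc4C(=O)OCC=C)[C@@H]3C(=C)[C@@H]1C | intermediate
26 | furan-3-carboxylic acid | CC(=O)O[C@@H]1C[C@@]23COC(=O)C2=C[C@H](O[Si](C)(C)C(C)(C)C)[C@@H](c4occc4C(O)=O)[C@@H]3C(=C)[C@@H]1C | intermediate
27 | acid chloride | CC(=O)O[C@@H]1C[C@@]23COC(=O)C2=C[C@H](O[Si](C)(C)C(C)(C)C)[C@@H](c4occc4C(Cl)=O)[C@@H]3C(=C)[C@@H]1C | intermediate
28 | diazomethyl ketone (ring A methylene decalin lactone, 2β-OTBS) | CC(=O)O[C@@H]1C[C@@]23COC(=O)C2=C[C@H](O[Si](C)(C)C(C)(C)C)[C@@H](c4occc4C(=O)C=[N+]=[N-])[C@@H]3C(=C)[C@@H]1C | intermediate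
29 | cyclopropyl ketone (cyclopropane C9–C11–C20, ring C closed) | CC(=O)O[C@@H]1C[C@@]23COC(=O)C2=C[C@H](O[Si](C)(C)C(C)(C)C)[C@H]2c4occc4C(=O)[C@@H]5C[C@]5([C@@H]1C)[C@@H]23 | intermediate
30 | silyl enol ether iodide (C12 OTMS enol ether, C20H2I) | CC(=O)O[C@@H]1C[C@@]23COC(=O)C2=C[C@H](O[Si](C)(C)C(C)(C)C)[C@H]2c4occc4C(O[Si](C)(C)C)=C[C@@](CI)([C@@H]1C)[C@@H]23 | intermediate
31 | iodo ketone (C20H2I on C9) | CC(=O)O[C@@H]1C[C@@]23COC(=O)C2=C[C@H](O[Si](C)(C)C(C)(C)C)[C@H]2c4occc4C(=O)C[C@@](CI)([C@@H]1C)[C@@H]23 | intermediate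
32 | silyl ether of the target (2β-OTBS) | CC(=O)O[C@@H]1C[C@@]23COC(=O)C2=C[C@H](O[Si](C)(C)C(C)(C)C)[C@H]2c4occc4C(=O)C[C@@](C)([C@@H]1C)[C@@H]23 | intermediate
33 | CNP0182929.1 (7β-acetoxy, 2β-hydroxy, 12-oxo; 8β- and 9β-methyl; 10α-H; 1β-H) | CC(=O)O[C@@H]1C[C@@]23COC(=O)C2=C[C@H](O)[C@H]2c4occc4C(=O)C[C@@](C)([C@@H]1C)[C@@H]23 | target

**Step count**
Total: 21 steps. Longest linear sequence: 20 steps (steps 1–4 and 6–21; step 5 is the one-step side branch).

**The three steps most likely to fail**

Step 6. The hindered diene (aryl group on C1, alkenyl group on C10) may react too slowly at low temperature, so that an uncatalysed or wrongly oriented pathway erodes enantiomeric purity or endo selectivity; the model-based choice of catalyst antipode may also prove reversed.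
Fallback: set out from 8 and 11 and run the cycloaddition with the achiral Lewis acid Me2AlCl in toluene at –40 °C. This should give 12 as the racemate, that is together with its mirror image ent-12 F1. Steps 7 to 9 then carry the mirror-image series along: hydroxy ester ent-13 F2, enol ether lactone ent-14 F3, keto lactone ent-15 F4 and alcohol ent-16 F5. The racemic alcohol is resolved with Candida antarctica lipase B and vinyl acetate in t-BuOMe. By the empirical rule for lipase acylation of secondary alcohols (as with trans-2-arylcyclohexanols), the (R)-carbinol ent-16 should be acetylated to the acetate of ent-16 F6, which is separated by chromatography. The unreacted (S)-carbinol 16 returns to the route at step 10.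

Step 14. Control over C7 may be lost, because the chair transition state with the axial aluminium-bound oxygen is penalised by its 1,3-diaxial contact with C19 and a boat-like array would deliver the equatorial alcohol.
Fallback: set out from aldehyde 23 and accept the cyclisation product with the wrong C7 configuration, the 7α-alcohol F7. Buffered Dess–Martin oxidation should give the β,γ-unsaturated C7 ketone F8. LiBH(s-Bu)3 in THF at –78 °C then delivers hydride from the α face, away from axial C19, to give the axial alcohol 24, where the route is rejoined at step 15.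

Step 18. The keto carbenoid may be consumed by insertion into the neighbouring C1–H bond or by dimerisation before it reaches the methylene group across the forming seven-membered ring.
Fallback: set out from acid 26. Activation with carbonyldiimidazole and reaction with Mg(O2CCH2CO2CH2CH=CH2)2 should give the β-keto allyl ester F9, and diazo transfer with 4-acetamidobenzenesulfonyl azide and Et3N the diazo keto ester F10. This stabilised acceptor–acceptor diazo compound, decomposed with Cu(acac)2 in toluene at 110 °C, should close the same two bonds to the cyclopropane keto ester F11. MgI2 in THF opens the doubly activated cyclopropane at the CH2 carbon to the iodo keto ester F12, and Bu3SnH with AIBN reduces it to the methyl keto ester F13. Pd(PPh3)4 with morpholine removes the allyl ester with decarboxylation and gives 32, where the route is rejoined at step 21.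

**Further compounds**
F1 | step 6 | ent-12 | CC(C)(C)[Si](C)(C)OCC[C@]1(C=O)[C@H](C(=O)OCC)CC(O[Si](C)(C)C(C)(C)C)=C(c2occc2C(=O)OCC=C)[C@H]1/C(C)=C/C
F2 | step 6 | ent-13 | CC(C)(C)[Si](C)(C)OCC[C@]1(CO)[C@H](C(=O)OCC)CC(O[Si](C)(C)C(C)(C)C)=C(c2occc2C(=O)OCC=C)[C@H]1/C(C)=C/C
F3 | step 6 | ent-14 | CC(C)(C)[Si](C)(C)OCC[C@]12COC(=O)[C@H]1CC(O[Si](C)(C)C(C)(C)C)=C(c3occc3C(=O)OCC=C)[C@H]2/C(C)=C/C
F4 | step 6 | ent-15 | CC(C)(C)[Si](C)(C)OCC[C@]12COC(=O)[C@H]1CC(=O)[C@H](c3occc3C(=O)OCC=C)[C@H]2/C(C)=C/C
F5 | step 6 | ent-16 | CC(C)(C)[Si](C)(C)OCC[C@]12COC(=O)[C@H]1C[C@@H](O)[C@H](c3occc3C(=O)OCC=C)[C@H]2/C(C)=C/C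
F6 | step 6 | acetate of ent-16 | CC(C)(C)[Si](C)(C)OCC[C@]12COC(=O)[C@H]1C[C@@H](OC(C)=O)[C@H](c3occc3C(=O)OCC=C)[C@H]2/C(C)=C/C
F7 | step 14 | 7α-alcohol (C7 epimer of 24) | O[C@H]1C[C@@]23COC(=O)C2=C[C@H](O[Si](C)(C)C(C)(C)C)[C@@H](c4occc4C(=O)OCC=C)[C@@H]3C(=C)[C@@H]1C
F8 | step 14 | C7 ketone | O=C1C[C@@]23COC(=O)C2=C[C@H](O[Si](C)(C)C(C)(C)C)[C@@H](c4occc4C(=O)OCC=C)[C@@H]3C(=C)[C@@H]1C
F9 | step 18 | β-keto allyl ester | CC(=O)O[C@@H]1C[C@@]23COC(=O)C2=C[C@H](O[Si](C)(C)C(C)(C)C)[C@@H](c4occc4C(=O)CC(=O)OCC=C)[C@@H]3C(=C)[C@@H]1C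
F10 | step 18 | diazo keto ester | CC(=O)O[C@@H]1C[C@@]23COC(=O)C2=C[C@H](O[Si](C)(C)C(C)(C)C)[C@@H](c4occc4C(=O)C(=[N+]=[N-])C(=O)OCC=C)[C@@H]3C(=C)[C@@H]1C
F11 | step 18 | cyclopropane keto ester | CC(=O)O[C@@H]1C[C@@]23COC(=O)C2=C[C@H](O[Si](C)(C)C(C)(C)C)[C@H]2c4occc4C(=O)[C@]5(C(=O)OCC=C)C[C@]5([C@@H]1C)[C@@H]23
F12 | step 18 | iodo keto ester | CC(=O)O[C@@H]1C[C@@]23COC(=O)C2=C[C@H](O[Si](C)(C)C(C)(C)C)[C@H]2c4occc4C(=O)C(C(=O)OCC=C)[C@@](CI)([C@@H]1C)[C@@H]23
F13 | step 18 | methyl keto ester | CC(=O)O[C@@H]1C[C@@]23COC(=O)C2=C[C@H](O[Si](C)(C)C(C)(C)C)[C@H]2c4occc4C(=O)C(C(=O)OCC=C)[C@@](C)([C@@H]1C)[C@@H]23
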